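all flasks: left-handed substrate 0.060 M; right-handed substrate 0.060 M

| charge | partner | protic impurity | remark | time |
|---|---|---|---|---|
| Wednesday's | 2.2 equiv | 3 mM | run made earlier |  |
| elm | 1.50 equiv | 3.00 mM |  | 6.0 d |
| larch | 1.50 equiv | 0.800 mM |  | 6.0 d |

Wednesday's run (percent of the left-handed substrate and right-handed substrate together charged)

| time / h | left-handed product / % | right-handed product / % |
|---|---|---|
| 4.00 | 29 | 2 |
| 8.00 | 37 | 0 |
| 15.0 | 40 | 2 |
| 25.0 | 45 | 2 |
| 48.0 | 48 | 0 |

(scatter of a reading: 1.5 percentage points)

- partner is single-handed; left-handed substrate and right-handed substrate are mirror images of each other, charged as a racemate, each of them at the stated concentration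
- an excess is below zero if the other one leads
- no earlier run changes the charge of protic impurity; that part of a forecast is a guess
- the handed part of partner does not stay in what it makes, so the products of the two hands are mirror images too

* which of the two ends with the higher excess of left-handed product over right-handed product in the product ("neither" if they lie within 2 percentage points) (elm / larch / neither)
* excess of left-handed product over right-handed product in the product at the end, elm
* excess of left-handed product over right-handed product in the product at the end, larch

The amounts in Wednesday's run, read as fractions of the racemate charged, formed a ladder. On the fastest rung, left-handed product reached 29% of the charge by 4.00 h, against a ceiling of 50%. On the slower rung it crept from 37% at 8.00 h to 48% at 48.0 h. On the slowest, right-handed product averaged 1.20%, that mean carrying a scatter of 0.67 percentage points. I read this as a kinetic resolution, so I took that mean over the last left-handed product, which gave 0.0250; this ratio of right-handed to left-handed product is the leak: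

excess = (1 − leak) / (1 + leak)

My reckoning gave 95.1% for Wednesday's run, and 89.9% with the mean right-handed product raised by two of those scatters. I carried this to elm and larch as an estimate, though their 6.0 d is 3.00 times the last reading, and no earlier run varied the protic impurity.

The forecast said neither, with 94% for elm and 96% for larch, judging that “Any product racemisation or slow-hand reaction is therefore small”. My central value lay between those two figures.

The simulation gave neither, with 89.4% for elm and 89.0% for larch, so the forecast for larch stood 7 points too high.

    partner + protic impurity → quenched reagent (k = 7.00 × 10⁻⁴ L mol⁻¹ s⁻¹)
    partner + left-handed substrate → left-handed product (k = 6.90 × 10⁻⁴ L mol⁻¹ s⁻¹)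
    partner ⇌ dormant form (K = 0.520, k = 2.80 × 10⁻⁵ s⁻¹)
    2 partner → self-condensation product (k = 1.20 × 10⁻⁴ L mol⁻¹ s⁻¹)
    partner + right-handed substrate → right-handed product (k = 1.20 × 10⁻⁵ L mol⁻¹ s⁻¹)

Elm ended with 47.9% left-handed product and 2.67% right-handed product, a leak of 0.0557, larger than the 0.0250 I had read from Wednesday's run, and the formula returns 89.4%. A neighbouring flask, elm charged with 2.50 equiv of partner instead, ended with 49.9% left-handed product and 5.22% right-handed product. Its leak was 0.105, which the formula turns into an excess of 81.0%.

The numbers in the tables were generated by integration with constants of no real substance; noise was put on by code.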